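(The earlier runs and the new flask are calculated on assumed constants; the scatter is artificial.)

A one-step world, with [reagent] at 0.600 M against [starting material] at 0.50 M, lets the target climb to a full yield, yet you read Monday's flask standing at 32.0% from 25.0 min to 90.0 min.

in all of them: starting material 0.50 M
- Monday's: reagent 0.60 M; second substrate 0.50 M; the very flask that is asked about, followed so far
- Tuesday's: reagent 0.60 M; second substrate 0.75 M; run made earlier
- flask: reagent 0.600 M; second substrate 0.500 M; time 2.0 h

| run | time / min | target / % |
|---|---|---|
| Monday's | 8.00 | 20.8 |
| Monday's | 15.0 | 27.7 |
| Monday's | 25.0 | 31.9 |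
| Monday's | 50.0 | 31.8 |
| Monday's | 90.0 | 32.2 |
| Tuesday's | 12.0 | 25.5 |
| Tuesday's | 25.0 | 27.5 |
| Tuesday's | 40.0 | 30.5 |
| Tuesday's | 50.0 | 30.0 |
| Tuesday's | 60.0 | 29.6 |

(scatter of a reading: 1 percentage point)

- midnight: at 2.0 h add reagent, 50.0% of the amount charged, then wait 4.0 h
- winter: change nothing and wait 4.0 h more
- summer: at 2.0 h add starting material, 50.0% of the amount charged, then wait 4.0 h

- additions leave the volume as it is
- the numbers in the tables scatter by 1 percentage point (one standard deviation)
- a reading or a percentage of target counts all its forms, free or not

- target, in percent of the starting material first charged, at 2.0 h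
- which option adds most target ("none" when 2 percentage points or less is all one gets) (midnight / winter / summer / none)
- target present, in percent of the starting material first charged, after midnight
- target present, in percent of the starting material first charged, after winter

So the first question is whether the clock still matters. Reading the rise against that plateau at 8.00 min gives a lifetime of 7.61 min, much shorter than the 2.0 h at which you look, which holds 15.8 lifetimes, so I expect no gain from the winter option.

The next question is which charge holds the plateau down. Tuesday's flask, with [second substrate] at 0.75 M against 0.50 M, reads 30.0% at 50.0 min where Monday's flask reads 31.8%, a difference of 1.8 percentage points against a scatter of 1 point, so second substrate is a weak lever.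

That points to reagent, and the number to carry is 0.266, the yield on reagent, [target] at the plateau over the [reagent] charged. My own reckoning, which is a wager, holds that yield fixed: the flask reads 32.0% now and after winter, summer leaves the reagent charge as it was and brings no gain, and midnight reaches 48.0%.

The forecast says 32% now, 32% after winter and 41% after midnight, which is lower than my figure, and it picks midnight: “This choice is uncertain, but reagent is the better bet.”

The flask gives 28.9% at 2.0 h, 27.8% after winter and 43.4% after midnight, so midnight adds 14 points while summer brings −1.2 points.

    starting material + reagent ⇌ target (K = 8.10 L mol⁻¹, k = 0.00130 L mol⁻¹ s⁻¹)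
    second substrate + reagent ⇌ second product (K = 1.20 L mol⁻¹, k = 0.00150 L mol⁻¹ s⁻¹)
    target ⇌ isomer of the product (K = 3.90, k = 0.00150 s⁻¹)
    reagent + target ⇌ idle adduct, settled at all times (K = 13.0 L mol⁻¹)
    2 starting material → homo dimer (k = 1.30 × 10⁻⁶ L mol⁻¹ s⁻¹)

Reckoned from these results, the yield on reagent is 0.241 at 2.0 h and 0.241 after midnight, so the added reagent paid at the old rate. A part of that gain comes from the binding of reagent and target into idle adduct: with that binding taken away, midnight adds 2.4 points to the flask instead of 14 points. On the neighbour charged with 0.36 M reagent, 0.266 promises 19.2% target, and that flask holds 16.2%.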